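The C8'–C9' bond sits in the middle of the saturated tether of the tridecyl chain (C1' on quinolone C2, C12' the carbinol carbon), and the target is cut there. This bond lies in a featureless polymethylene stretch, seven CH2 groups from the 4-quinolone ring and two from the tertiary carbinol. It can therefore be forged as a C8'=C9' alkene by cross-metathesis of two terminal olefins without protecting N1–H, C4=O or the OH; hydrogenation in the same flask then delivers the target directly. The metathesis precursor, 2-(non-8-enyl)quinolin-4(1H)-one, comes in one step from lateral alkylation of the 2-methylquinolin-4(1H)-one dianion; its partner is 2-methylhex-5-en-2-ol.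

Key step: step 2

Remark: the target has no stereocentre (C12' carries two identical methyl groups), so it is achiral and no enantiocontrol is needed; the E/Z geometry of the transient alkene is erased by hydrogenation.

Step 1
Reactants: 1 2-methylquinolin-4(1H)-one; 2 8-bromooct-1-ene
Product: 4 2-(non-8-en-1-yl)quinolin-4(1H)-one, via dilithio dianion 3 (not isolated)
Conditions: n-BuLi (2.3 equiv), THF, −78 → 0 °C; then 2 (1.0 equiv), 0 °C → rt; 1 M aq HCl to pH 7
Reagents that add atoms: none
Why: Dianion (lateral metalation) alkylation: the second equivalent of n-BuLi deprotonates the 2-methyl group of the lithium quinolin-4-olate, and the resulting carbanion, the last-formed and most basic site, should attack the primary bromide by SN2 at carbon in preference to N1 or O4.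

Step 2
Reactants: 4 2-(non-8-en-1-yl)quinolin-4(1H)-one; 5 2-methylhex-5-en-2-ol
Product: 7 2-(12-hydroxy-12-methyltridecyl)quinolin-4(1H)-one, via cross-metathesis alkene 6 (not isolated)
Conditions: Hoveyda–Grubbs II catalyst (5 mol%), 1,4-benzoquinone (10 mol%), 5 (4 equiv), CH2Cl2, 40 °C, Ar sweep; then same flask: MeOH, 10% Pd/C, H2 (1 atm), rt
Reagents that add atoms: none
Why: The ruthenium carbene initiates on the unhindered terminal alkene of 4 or 5, and successive [2+2] cycloaddition/cycloreversion through ruthenacyclobutanes exchanges the two =CH2 termini for each other, so that C8' of 4 becomes doubly bonded to C9' (the former C5 of 5) while ethylene leaves the solution. This is an olefin cross-metathesis of two terminal (type I) alkenes, followed in the same flask by heterogeneous Pd-catalysed hydrogenation of the new 1,2-disubstituted alkene. No ring is closed and no stereocentre is formed, and the E/Z mixture of 6 is of no consequence because hydrogenation removes the double bond. The step needs cross-coupling over homodimerisation of 4, which the fourfold excess of cheap 5 should secure statistically (the homodimer of 5 stays metathesis-active and delivers the same fragment), and it needs the double bond of 4 not to migrate before metathesis, which would give chain-shortened homologues, hence the benzoquinone additive. The joining site lies seven CH2 groups from the quinolone ring and two from the carbinol carbon, so neither N1–H, C4=O nor the free OH should interfere sterically or electronically, and no protecting group is needed. In the hydrogenation stage only the isolated C8'=C9' bond should react, because the vinylogous-amide C2=C3 bond and the benzo ring of the quinolone are inert to H2/Pd-C at 1 atm and rt and the tertiary alcohol is neither allylic nor benzylic.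

Compound list
1 | 2-methylquinolin-4(1H)-one (4-hydroxy-2-methylquinoline) | Cc1cc(=O)c2ccccc2[nH]1 | starting material
2 | 8-bromooct-1-ene | C=CCCCCCCBr | starting material
3 | dilithio dianion of 1 (lithium 2-(lithiomethyl)quinolin-4-olate) | [Li+].[Li+].[CH2-]c1cc([O-])c2ccccc2n1 | intermediate
4 | 2-(non-8-en-1-yl)quinolin-4(1H)-one | C=CCCCCCCCc1cc(=O)c2ccccc2[nH]1 | intermediate
5 | 2-methylhex-5-en-2-ol | CC(C)(O)CCC=C | starting material
6 | 2-(12-hydroxy-12-methyltridec-8-en-1-yl)quinolin-4(1H)-one (E/Z mixture) | CC(C)(O)CCC=CCCCCCCCc1cc(=O)c2ccccc2[nH]1 | intermediate
7 | 2-(12-hydroxy-12-methyltridecyl)quinolin-4(1H)-one | CC(C)(O)CCCCCCCCCCCc1cc(=O)c2ccccc2[nH]1 | target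

Total step count: 2
Longest linear sequence: 2 steps (1 → 4 → 7)

Steps most likely to fail (the route has only two steps, so both are ranked):

1. Step 2 (key step). What may go wrong: slow deactivation of the ruthenium carbene by coordination to the quinolone (O4, or N1 of the minor 4-hydroxyquinoline tautomer), together with low solubility of 4 in CH2Cl2. Self-metathesis of 5 and double-bond migration along the chain of 4 would then outrun the cross-coupling, and migration leads after hydrogenation to chain-shortened homologues that are hard to separate. Fallback: the same C8'–C9' bond is formed before the heterocycle is present. The fallback sets out from 2 and 5: cross-metathesis (Hoveyda–Grubbs II catalyst, benzoquinone, CH2Cl2, 40 °C) should give (E/Z)-12-bromo-2-methyldodec-5-en-2-ol F1. n-BuLi (1 equiv, THF, −78 °C) converts it into lithium 12-bromo-2-methyldodec-5-en-2-olate F2, which is added to dianion 3, generated from 1 as in step 1. SN2 at the primary bromide and neutralisation with aq HCl should give 6, here isolated. The fallback comes back to the route at 6, which is hydrogenated under the conditions of the second stage of step 2.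

2. Step 1. What may go wrong: incomplete lateral metalation because the monolithium salt of 1 is sparingly soluble in THF. Alkylation at nitrogen or oxygen, loss of the bromide by E2 elimination, or double alkylation at C1' through proton exchange between 3 and the product anion could then compete. Fallback: the quinolone is masked as a soluble 4-chloroquinoline that needs only one deprotonation. The fallback sets out from 1: POCl3 (neat, 100 °C) should give 4-chloro-2-methylquinoline F3. LDA (1.1 equiv, THF, −78 °C) should give 4-chloro-2-(lithiomethyl)quinoline F4, which is alkylated with 2 to give 4-chloro-2-(non-8-en-1-yl)quinoline F5. Hydrolysis of the 4-chloro group (NaOAc, AcOH/H2O, 110 °C) should then bring the fallback back to the route at 4.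

Further compounds
F1 | step 2 | (E/Z)-12-bromo-2-methyldodec-5-en-2-ol | CC(C)(O)CCC=CCCCCCCBr
F2 | step 2 | lithium 12-bromo-2-methyldodec-5-en-2-olate | [Li+].CC(C)([O-])CCC=CCCCCCCBr
F3 | step 1 | 4-chloro-2-methylquinoline | Cc1cc(Cl)c2ccccc2n1
F4 | step 1 | 4-chloro-2-(lithiomethyl)quinoline | [Li+].[CH2-]c1cc(Cl)c2ccccc2n1
F5 | step 1 | 4-chloro-2-(non-8-en-1-yl)quinoline | C=CCCCCCCCc1cc(Cl)c2ccccc2n1
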